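Take the easy case first: a flask in which starting material meets coupling partner and nothing else happens.

starting material 20 mM (in portions, 4); coupling partner 0.800 equiv; second substrate 5.00 equiv; time 15 d; the portions of starting material follow each other after 2.5 h, the first at the start

    starting material + coupling partner → target (k1 = 32 M⁻¹ h⁻¹)
    second substrate + coupling partner → second product (k2 = 0.24 M⁻¹ h⁻¹)
    starting material + second substrate → cross product (k3 = 8.3 M⁻¹ h⁻¹)
    target ⇌ isomer of the product (K4 = 0.19, k4 = 0.015 h⁻¹)

- the reaction counts as stopped when no species that holds the starting material changes by six tenths of a point or more over the second half of the time
- run time (flask): 15 d

- at 15 d, what has stopped the reaction, if anything has (all of the starting material has reacted / forward and back rates have come level / it is still moving)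
- conversion of starting material at 15 d
- amount of target at 15 d, in percent of the starting material charged
- amount of cross product at 15 d, in percent of the starting material charged
- amount of isomer of the product at 15 d, in percent of the starting material charged

With the coupling step alone, the coupling partner is the limiting reagent and target stops at 80.0%.

Now add the cross step. The flask holds 16.0 mM of coupling partner against 100 mM of second substrate. Starting material stands in both rates and cancels from their ratio. Define the capture odds, the selectivity factor, as the coupling rate over the cross rate:

capture odds at charge = 0.617

Odds of one are the even split, the zero of this scale, and this flask stands below it. The coupling side gets odds/(one + odds):

share at charge = 38.2%

Next come the side step and the running down of both partners. The portions take 7.50 h, and over that time the side step, reckoned at the charged concentrations, takes about 2.88 mM of coupling partner. Reckoned at the midpoint of those losses: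

coupling partner = 10.7 mM, second substrate = 92.4 mM

mid-run odds = 0.448, share = 31.0%

Last comes the isomerisation. Its relaxation half-life of 0.307 d is short against 15 d, so that share splits between target and isomer of the product at the equilibrium constant 0.19. My reckoning gives target 26.0%, isomer of the product 4.94% and cross product 69.0%. With the other concentrations as charged, the cross step by itself halves starting material in 0.84 h, so conversion comes to 100%.

The forecast says all of the starting material has reacted, with conversion 100%, target 26.6%, cross product 68.3% and isomer of the product 5.1%. Its ground is that the second substrate “beats the coupling partner about two to one as that partner is depleted”. Its cross product lies 0.74 percentage points below mine.

The simulation gives all of the starting material has reacted, with conversion 100%, target 26.6%, cross product 68.3% and isomer of the product 5.06%. In this flask the ratio of coupled material to cross product at 15 d reads 0.464, beside the mid-run odds of 0.448. The neighbouring flask with 3.20 equiv of coupling partner starts above the even point, at charged odds of 2.47. The same midpoint reckoning, with that flask's own losses, puts its odds at 2.16, which reckons to 31.6% cross product. That neighbouring flask gives 31.6% cross product, 57.4% target and 10.9% isomer of the product.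

The rate constants stand for no real mixture; the result is computed.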